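**Retrosynthetic overview**
1. Target ⇒ (3R)-3-hydroxy-β,ψ-caroten-4-one; the C4 stereocentre is set last by hydride delivery directed by the C3 hydroxyl.
2. C40 ⇒ ring C15 phosphonium salt + C25 apo-lycopenal (Wittig, C11=C12); C25 ⇒ ψ-C15 phosphonium salt + C10 dialdehyde (Wittig, C11'=C12').
3. Ring C15 salt ⇒ tertiary enynyl carbinol; the C4–O bond and the ring C5=C6 bond form together in an anodic, aminoxyl-catalysed oxidative 1,3-transposition (key step); C6–C7 comes from acetylide addition to a C9 enone.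
4. C9 enone ⇒ (4R,6R)-actinol; Mitsunobu inversion gives the C3 configuration, then desaturation.
5. Rings: the only ring is bought intact in actinol; no ring is formed in the route.

Assumption: (4R,6R)-actinol (bulk intermediate of technical zeaxanthin manufacture), (2E)-3-methylpent-2-en-4-yn-1-ol, (3E,5E)-pseudoionone and the C10 dialdehyde are bought as such; carotenoid numbering (C3, C4, C6 ...) is used in the explanations.

**Step 1**
Reactants: 1 (4R,6R)-4-hydroxy-2,2,6-trimethylcyclohexan-1-one (actinol)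
Product: 2 (4S,6R)-4-(benzoyloxy)-2,2,6-trimethylcyclohexan-1-one
Conditions: BzOH (1.5 equiv), PPh3 (1.5 equiv), DIAD (1.5 equiv), THF, 0 to 20 °C
Reagents that add atoms: benzoic acid, OC(=O)c1ccccc1
Why: Mitsunobu esterification displaces the alkoxyphosphonium by SN2, so the bought carbinol centre is inverted cleanly (4R to 4S, axial OH to equatorial ester); this carbon becomes C3 of the target and the benzoate is the only protecting group needed.

**Step 2**
Reactants: 2 (4S,6R)-4-(benzoyloxy)-2,2,6-trimethylcyclohexan-1-one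
Product: 3 (4R)-4-(benzoyloxy)-2,6,6-trimethylcyclohex-2-en-1-one
Conditions: IBX (2.2 equiv), DMSO/fluorobenzene 1:2, 70 °C
Reagents that add atoms: none
Why: IBX desaturation of the ketone through its only possible enol gives the enone and erases the C6 centre; the ester carbon is untouched and its label changes from S to R only because the CIP priorities of the ring branches change.

**Step 3**
Reactants: 3 (4R)-4-(benzoyloxy)-2,6,6-trimethylcyclohex-2-en-1-one; 4 (2E)-3-methylpent-2-en-4-yn-1-ol
Product: 6 (1R,4R)-4-hydroxy-4-[(3E)-5-hydroxy-3-methylpent-3-en-1-yn-1-yl]-3,5,5-trimethylcyclohex-2-en-1-yl benzoate, via dilithio enynol 5 (not isolated)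
Conditions: 4 (1.5 equiv), n-BuLi (3.0 equiv), THF, −78 to −20 °C; CeCl3 (1.6 equiv), −78 °C; then 3, −78 °C, 2 h; H2O quench
Reagents that add atoms: none
Why: 1,2-addition of the CeCl3-activated lithium acetylide to the enone carbonyl (organocerium-type addition, ketone-selective over the benzoate at −78 °C) forms the C6–C7 bond; attack anti to the pseudoaxial gem-methyl should give mainly the drawn carbinol epimer, but this centre is erased in step 5, so its configuration is immaterial.

**Step 4**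
Reactants: 6 (1R,4R)-4-hydroxy-4-[(3E)-5-hydroxy-3-methylpent-3-en-1-yn-1-yl]-3,5,5-trimethylcyclohex-2-en-1-yl benzoate
Product: 7 (1R,4R)-4-[(3E)-5-(acetyloxy)-3-methylpent-3-en-1-yn-1-yl]-4-hydroxy-3,5,5-trimethylcyclohex-2-en-1-yl benzoate
Conditions: Ac2O (1.1 equiv), pyridine, CH2Cl2, 0 °C
Reagents that add atoms: acetic anhydride, CC(=O)OC(C)=O
Why: selective acetylation of the primary allylic OH (the hindered tertiary OH is inert without an acyl-transfer catalyst) masks it against the oxidation in step 5 and makes it the leaving group for step 7.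

**Step 5**
Reactants: 7 (1R,4R)-4-[(3E)-5-(acetyloxy)-3-methylpent-3-en-1-yn-1-yl]-4-hydroxy-3,5,5-trimethylcyclohex-2-en-1-yl benzoate
Product: 8 (1R)-4-[(3E)-5-(acetyloxy)-3-methylpent-3-en-1-yn-1-yl]-3,5,5-trimethyl-2-oxocyclohex-3-en-1-yl benzoate
Conditions: undivided cell, graphite anode, Pt cathode; 4-acetamido-TEMPO (15 mol%), nBu4NBF4 (0.1 M), MeCN/HFIP 9:1, constant current 5 mA cm−2, 2.4 F mol−1, 20 °C
Reagents that add atoms: none
Why: Proposed new method: anodic oxidation turns the aminoxyl into its oxoammonium cation, which captures the tertiary alcohol as an N–O adduct that has no α-hydrogen; HFIP-assisted ionisation to the alkyne- and alkene-stabilised allyl cation and return of the oxygen at the secondary terminus (C4) gives the transposed adduct, which loses its α-hydrogen to give the C4 ketone and the hydroxylamine, the latter being re-oxidised at the anode while protons are reduced to H2 at the cathode, so the C4–O bond and the ring C5=C6 bond form without a chemical oxidant; the closest known reaction type is the Babler–Dauben oxidative 1,3-transposition of tertiary allylic alcohols with stoichiometric chlorochromate or oxoammonium salts, combined with aminoxyl-mediated anodic alcohol oxidation; no stereocentre is formed and the C3 ester centre is not involved.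

**Step 6**
Reactants: 8 (1R)-4-[(3E)-5-(acetyloxy)-3-methylpent-3-en-1-yn-1-yl]-3,5,5-trimethyl-2-oxocyclohex-3-en-1-yl benzoate
Product: 9 (1R)-4-[(1Z,3E)-5-(acetyloxy)-3-methylpenta-1,3-dien-1-yl]-3,5,5-trimethyl-2-oxocyclohex-3-en-1-yl benzoate
Conditions: H2 (1 atm, stopped at 1.0 equiv uptake), Pd/CaCO3 poisoned with Pb(OAc)2, quinoline, EtOAc, 0 °C
Reagents that add atoms: none
Why: Lindlar-type syn semihydrogenation reduces only the alkyne and gives the (7Z)-dienone, leaving the tri- and tetrasubstituted alkenes, both esters and the ketone untouched; the strained Z bond is corrected in step 7.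

**Step 7**
Reactants: 9 (1R)-4-[(1Z,3E)-5-(acetyloxy)-3-methylpenta-1,3-dien-1-yl]-3,5,5-trimethyl-2-oxocyclohex-3-en-1-yl benzoate
Product: 10 {(2E,4E)-5-[(4R)-4-(benzoyloxy)-2,6,6-trimethyl-3-oxocyclohex-1-en-1-yl]-3-methylpenta-2,4-dien-1-yl}triphenylphosphonium bromide
Conditions: PPh3·HBr (1.05 equiv), MeOH, 20 to 40 °C; crystallisation from EtOAc
Reagents that add atoms: triphenylphosphine hydrobromide, Br.c1ccc(cc1)P(c1ccccc1)c1ccccc1
Why: acid-promoted SN1 ionisation of the allylic acetate and capture of the pentadienyl cation by PPh3 at the primary terminus gives the Wittig salt (the C4 ketone cannot ionise and the benzoate is acid-stable); bond rotation in the delocalised cation relaxes the hindered 7Z bond to 7E, and any residual Z isomer is equilibrated in step 11.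

**Step 8**
Reactants: 11 (3E,5E)-6,10-dimethylundeca-3,5,9-trien-2-one (pseudoionone)
Product: 12 (4E,6E)-3,7,11-trimethyldodeca-1,4,6,10-tetraen-3-ol (racemic)
Conditions: CH2=CHMgBr (1.2 equiv), THF, −20 to 0 °C; H2O quench
Reagents that add atoms: vinylmagnesium bromide, C=C[Mg]Br
Why: Grignard 1,2-addition to the dienone carbonyl gives the tertiary vinyl carbinol; its racemic centre is destroyed in step 9.

**Step 9**
Reactants: 12 (4E,6E)-3,7,11-trimethyldodeca-1,4,6,10-tetraen-3-ol
Product: 13 [(2E,4E,6E)-3,7,11-trimethyldodeca-2,4,6,10-tetraen-1-yl]triphenylphosphonium bromide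
Conditions: PPh3·HBr (1.05 equiv), MeOH, 20 °C; crystallisation from EtOAc
Reagents that add atoms: triphenylphosphine hydrobromide, Br.c1ccc(cc1)P(c1ccccc1)c1ccccc1
Why: SN1' phosphonium salt formation with allylic transposition (ionisation of the tertiary carbinol, PPh3 attack at the terminal CH2) gives the conjugated salt, and crystallisation delivers the (2E) isomer.

**Step 10**
Reactants: 13 [(2E,4E,6E)-3,7,11-trimethyldodeca-2,4,6,10-tetraen-1-yl]triphenylphosphonium bromide; 14 (2E,4E,6E)-2,7-dimethylocta-2,4,6-trienedial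
Product: 16 (2E,4E,6E,8E,10E,12E,14E)-2,7,11,15,19-pentamethylicosa-2,4,6,8,10,12,14,18-octaenal (C25 apo-12'-lycopenal), via ψ-C15 ylide 15 (not isolated)
Conditions: NaOMe (1.1 equiv), CH2Cl2/MeOH, 0 °C, slow addition of the ylide to 14 (3 equiv); then n-heptane, 95 °C, 2 h
Reagents that add atoms: none
Why: Wittig olefination at one aldehyde of the excess symmetrical dialdehyde forms C11'=C12', and heating equilibrates the new disubstituted bond to E.

**Step 11**
Reactants: 10 {(2E,4E)-5-[(4R)-4-(benzoyloxy)-2,6,6-trimethyl-3-oxocyclohex-1-en-1-yl]-3-methylpenta-2,4-dien-1-yl}triphenylphosphonium bromide; 16 C25 apo-12'-lycopenal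
Product: 19 (3R)-3-hydroxy-β,ψ-caroten-4-one, via ring C15 ylide 17 (not isolated), via (3R)-4-oxo-β,ψ-caroten-3-yl benzoate 18 (not isolated)
Conditions: NaOMe (2.2 equiv), CH2Cl2/MeOH, argon, 0 to 20 °C, 4 h; then n-heptane/EtOH, reflux, 3 h, dark
Reagents that add atoms: none
Why: Wittig olefination forms C11=C12, the excess methoxide then removes the benzoate by transesterification (fast next to the ketone), and heating equilibrates Z bonds to all-E; C3 is not touched, and strict exclusion of air prevents enediol oxidation of the α-ketol.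

**Step 12**
Reactants: 19 (3R)-3-hydroxy-β,ψ-caroten-4-one
Product: 20 (3R,4R)-β,ψ-carotene-3,4-diol (target)
Conditions: Me4NBH(OAc)3 (4 equiv), AcOH (3 equiv), CH2Cl2/MeCN 1:1, −20 °C, argon, dark
Reagents that add atoms: none
Why: Saksena–Evans hydroxyl-directed reduction: the C3 alkoxy(acetoxy)borohydride delivers hydride intramolecularly to C4 on the face of the C3–O bond, so the new OH is trans to it and C4 is set as R under control of the bought centre.

**Compound list**
1 | (4R,6R)-4-hydroxy-2,2,6-trimethylcyclohexan-1-one (actinol) | O=C1C(C)(C)C[C@H](O)C[C@H]1C | starting material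
2 | (4S,6R)-4-(benzoyloxy)-2,2,6-trimethylcyclohexan-1-one | O=C1C(C)(C)C[C@@H](OC(=O)c2ccccc2)C[C@H]1C | intermediate
3 | (4R)-4-(benzoyloxy)-2,6,6-trimethylcyclohex-2-en-1-one | O=C1C(C)=C[C@H](OC(=O)c2ccccc2)CC1(C)C | intermediate
4 | (2E)-3-methylpent-2-en-4-yn-1-ol | C#C/C(C)=C/CO | starting material
5 | dilithio enynol (O,C-dilithiated 4) | [Li]C#C/C(C)=C/CO[Li] | intermediate (not isolated)
6 | (1R,4R)-4-hydroxy-4-[(3E)-5-hydroxy-3-methylpent-3-en-1-yn-1-yl]-3,5,5-trimethylcyclohex-2-en-1-yl benzoate (expected major carbinol epimer) | O[C@@]1(C#C/C(C)=C/CO)C(C)=C[C@H](OC(=O)c2ccccc2)CC1(C)C | intermediate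
7 | (1R,4R)-4-[(3E)-5-(acetyloxy)-3-methylpent-3-en-1-yn-1-yl]-4-hydroxy-3,5,5-trimethylcyclohex-2-en-1-yl benzoate | O[C@@]1(C#C/C(C)=C/COC(C)=O)C(C)=C[C@H](OC(=O)c2ccccc2)CC1(C)C | intermediate
8 | (1R)-4-[(3E)-5-(acetyloxy)-3-methylpent-3-en-1-yn-1-yl]-3,5,5-trimethyl-2-oxocyclohex-3-en-1-yl benzoate | CC(=O)OC/C=C(\C)C#CC1=C(C)C(=O)[C@H](OC(=O)c2ccccc2)CC1(C)C | intermediate
9 | (1R)-4-[(1Z,3E)-5-(acetyloxy)-3-methylpenta-1,3-dien-1-yl]-3,5,5-trimethyl-2-oxocyclohex-3-en-1-yl benzoate | CC(=O)OC/C=C(C)/C=C\C1=C(C)C(=O)[C@H](OC(=O)c2ccccc2)CC1(C)C | intermediate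
10 | {(2E,4E)-5-[(4R)-4-(benzoyloxy)-2,6,6-trimethyl-3-oxocyclohex-1-en-1-yl]-3-methylpenta-2,4-dien-1-yl}triphenylphosphonium bromide | [Br-].c1ccccc1[P+](c1ccccc1)(c1ccccc1)C/C=C(C)/C=C/C1=C(C)C(=O)[C@H](OC(=O)c2ccccc2)CC1(C)C | intermediate
11 | (3E,5E)-6,10-dimethylundeca-3,5,9-trien-2-one (pseudoionone) | CC(C)=CCC/C(C)=C/C=C/C(C)=O | starting material
12 | (4E,6E)-3,7,11-trimethyldodeca-1,4,6,10-tetraen-3-ol (racemic) | CC(C)=CCC/C(C)=C/C=C/C(C)(O)C=C | intermediate
13 | [(2E,4E,6E)-3,7,11-trimethyldodeca-2,4,6,10-tetraen-1-yl]triphenylphosphonium bromide | [Br-].CC(C)=CCC/C(C)=C/C=C/C(C)=C/C[P+](c1ccccc1)(c1ccccc1)c1ccccc1 | intermediate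
14 | (2E,4E,6E)-2,7-dimethylocta-2,4,6-trienedial | O=C/C(C)=C/C=C/C=C(C)/C=O | starting material
15 | ψ-C15 ylide, (2E,4E,6E)-3,7,11-trimethyldodeca-2,4,6,10-tetraenylidene(triphenyl)phosphorane | CC(C)=CCC/C(C)=C/C=C/C(C)=C/C=P(c1ccccc1)(c1ccccc1)c1ccccc1 | intermediate (not isolated)
16 | (2E,4E,6E,8E,10E,12E,14E)-2,7,11,15,19-pentamethylicosa-2,4,6,8,10,12,14,18-octaenal (C25 apo-12'-lycopenal) | CC(C)=CCC/C(C)=C/C=C/C(C)=C/C=C/C(C)=C/C=C/C=C(C)/C=O | intermediate
17 | ring C15 ylide (ylide of 10) | c1ccccc1P(c1ccccc1)(c1ccccc1)=C/C=C(C)/C=C/C1=C(C)C(=O)[C@H](OC(=O)c2ccccc2)CC1(C)C | intermediate (not isolated)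
18 | (3R)-4-oxo-β,ψ-caroten-3-yl benzoate (all-E) | CC(C)=CCC/C(C)=C/C=C/C(C)=C/C=C/C(C)=C/C=C/C=C(C)/C=C/C=C(C)/C=C/C1=C(C)C(=O)[C@H](OC(=O)c2ccccc2)CC1(C)C | intermediate (not isolated)
19 | (3R)-3-hydroxy-β,ψ-caroten-4-one (all-E) | CC(C)=CCC/C(C)=C/C=C/C(C)=C/C=C/C(C)=C/C=C/C=C(C)/C=C/C=C(C)/C=C/C1=C(C)C(=O)[C@H](O)CC1(C)C | intermediate
20 | (3R,4R)-β,ψ-carotene-3,4-diol (all-E, trans-diol) | CC(C)=CCC/C(C)=C/C=C/C(C)=C/C=C/C(C)=C/C=C/C=C(C)/C=C/C=C(C)/C=C/C1=C(C)[C@@H](O)[C@H](O)CC1(C)C | target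

**Step count and risk**
Total steps: 12. Longest linear sequence: 9 (steps 1 to 7, then 11 and 12).

Most likely to fail:

Step 5 (the proposed anodic oxidative transposition). The risks are opening on the alkyne side to an allenyl/enone product, participation of the neighbouring benzoate in the allyl cation, and anodic over-oxidation. The fallback uses known chemistry in two stages and no electrolysis. It sets out from 7: Ph3SiOReO3 (2 mol%), Et2O, −40 to 0 °C, effects a redox-neutral perrhenate-ester 1,3-transposition to the conjugated secondary alcohol (1R,2RS)-4-[(3E)-5-(acetyloxy)-3-methylpent-3-en-1-yn-1-yl]-2-hydroxy-3,5,5-trimethylcyclohex-3-en-1-yl benzoate F4 (both C2 epimers are usable). MnO2 in CH2Cl2 at 20 °C then oxidises the allylic alcohol, and the route is rejoined at 8.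

Step 3 (acetylide addition to a hindered enone in the presence of the benzoate). The fallback removes the ester before the organometallic step and reinstalls it afterwards by reactivity order. It sets out from 3: K2CO3 in MeOH at 0 °C gives (4R)-4-hydroxy-2,6,6-trimethylcyclohex-2-en-1-one F1. Excess dilithio enynol 5 (3.2 equiv, CeCl3, THF, −78 to 0 °C) adds to the ketone of the alkoxide and gives (1R,4R)-1-[(3E)-5-hydroxy-3-methylpent-3-en-1-yn-1-yl]-2,6,6-trimethylcyclohex-2-ene-1,4-diol F2. Ac2O (1.05 equiv) in pyridine at −20 °C acetylates only the primary OH to (2E)-5-[(1R,4R)-1,4-dihydroxy-2,6,6-trimethylcyclohex-2-en-1-yl]-3-methylpent-2-en-4-yn-1-yl acetate F3. BzCl in pyridine at 0 °C then benzoylates the secondary allylic OH (the tertiary OH is inert), and the route is rejoined at 7.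

Step 12 (directed reduction of a polyene-conjugated ketone; the 4-hydroxy product is acid-labile and the ketone may be sluggish). The fallback gives up direction and uses separation with recycling. It sets out from 19: NaBH4 with CeCl3·7H2O in MeOH/THF at −40 °C (Luche 1,2-reduction) gives 20 together with the cis isomer (3R,4S)-β,ψ-carotene-3,4-diol F5. The two diastereomers are separated by chromatography, and F5 is returned to 19 by MnO2 oxidation of its allylic 4-OH for another pass; the fallback comes back to the route at 20.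

**Further compounds**
F1 | step 3 | (4R)-4-hydroxy-2,6,6-trimethylcyclohex-2-en-1-one | O=C1C(C)=C[C@H](O)CC1(C)C
F2 | step 3 | (1R,4R)-1-[(3E)-5-hydroxy-3-methylpent-3-en-1-yn-1-yl]-2,6,6-trimethylcyclohex-2-ene-1,4-diol | O[C@@]1(C#C/C(C)=C/CO)C(C)=C[C@H](O)CC1(C)C
F3 | step 3 | (2E)-5-[(1R,4R)-1,4-dihydroxy-2,6,6-trimethylcyclohex-2-en-1-yl]-3-methylpent-2-en-4-yn-1-yl acetate | O[C@@]1(C#C/C(C)=C/COC(C)=O)C(C)=C[C@H](O)CC1(C)C
F4 | step 5 | (1R,2RS)-4-[(3E)-5-(acetyloxy)-3-methylpent-3-en-1-yn-1-yl]-2-hydroxy-3,5,5-trimethylcyclohex-3-en-1-yl benzoate | CC(=O)OC/C=C(\C)C#CC1=C(C)C(O)[C@H](OC(=O)c2ccccc2)CC1(C)C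
F5 | step 12 | (3R,4S)-β,ψ-carotene-3,4-diol | CC(C)=CCC/C(C)=C/C=C/C(C)=C/C=C/C(C)=C/C=C/C=C(C)/C=C/C=C(C)/C=C/C1=C(C)[C@H](O)[C@H](O)CC1(C)C
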